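**Assumption:** the target is taken exactly as its SMILES defines it. ent-Kaurane locants are used throughout (ring A = C1–C5, C10; ring B = C5, C6, C8, C9, C10; ring C = C8, C9, C11–C14; lactone C7(=O)–O–C20; side chain C15–C17). α is the face of C20 on C10, β the opposite face (1α-OAc, 5β-H, 6β-OH, 9β-H, 11β-OH, 13β side chain).

## Retrosynthetic overview

1. Target ⇐ 11-ketone 22 (face-selective reduction) ⇐ ring-C enone 19 + methyl 2-bromoacrylate (C13–C16 bond, new nickel-catalysed reductive conjugate alkenylation).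
2. Ring B (C6–C8 bond, 6-OH) ⇐ retro-Claisen/aldol of an 8-acetyl lactone onto a C6 aldehyde; ring C ⇐ Birch reductive acetylation of an aromatic lactone (the anisole ring becomes ring C).
3. Lactone (C7) ⇐ hydroxyl-directed C–H carbonylation; quaternary C10 and the C9–C10 bond ⇐ semipinacol 1,2-aryl shift (C1 → C10) of a 2,3-epoxy alcohol, the key step.
4. Ring A ⇐ Robinson annulation (isobutyraldehyde + methyl vinyl ketone), asymmetric vinyl conjugate addition with formaldehyde trapping, then anisole addition.
5. Order of ring formation: ring A → aryl ring attached and shifted to C10 → lactone → ring C dearomatised → ring B.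

## Route

Step 1
Reactants: 1 2-methylpropanal; 2 but-3-en-2-one
Product: 3 4,4-dimethylcyclohex-2-en-1-one
Conditions: H2SO4 (cat.), toluene, 45 °C then reflux (Dean–Stark)
Reagents that add atoms: none
Why: Acid-catalysed Michael addition of the aldehyde enol to the enone followed by intramolecular aldol condensation (Robinson annulation) gives this enone in one pot, and no stereocenter is formed.

Step 2
Reactants: 3 4,4-dimethylcyclohex-2-en-1-one; 4 vinylmagnesium bromide
Product: 6 (2R,3S)-3-ethenyl-2-(hydroxymethyl)-4,4-dimethylcyclohexan-1-one, via bromomagnesium enolate 5 (not isolated)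
Conditions: 4 (1.3 equiv), CuBr·SMe2 (5 mol %), Josiphos-type ferrocenyl diphosphine (6 mol %, the enantiomer that gives 3S), t-BuOMe, −78 °C; then monomeric CH2O in THF, −78 °C; aq NH4Cl
Reagents that add atoms: formaldehyde (C=O)
Why: Copper-catalysed asymmetric conjugate addition of the Grignard reagent sets C5 under ligand control and gives a regiodefined magnesium enolate, which formaldehyde traps anti to the new vinyl group (tandem conjugate addition–aldol), placing C20 on the correct α-carbon.

Step 3
Reactants: 6 (2R,3S)-3-ethenyl-2-(hydroxymethyl)-4,4-dimethylcyclohexan-1-one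
Product: 8 (3R)-3-ethenyl-4,4-dimethyl-2-methylidenecyclohexan-1-one, via mesylate 7 (not isolated)
Conditions: MsCl (1.2 equiv), Et3N (4 equiv), CH2Cl2, 0 °C → rt; used at once
Reagents that add atoms: none
Why: Mesylation of the primary alcohol and E1cB β-elimination (C10–H is α to the ketone) give the exocyclic enone without touching the C5 stereocenter.

Step 4
Reactants: 9 anisole; 8 (3R)-3-ethenyl-4,4-dimethyl-2-methylidenecyclohexan-1-one
Product: 11 (1S,3R)-3-ethenyl-1-(2-methoxyphenyl)-4,4-dimethyl-2-methylidenecyclohexan-1-ol, via (2-methoxyphenyl)lithium 10 (not isolated)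
Conditions: 9, n-BuLi, TMEDA, Et2O, 0 °C → rt; then 8, THF, −78 °C; aq NH4Cl
Reagents that add atoms: none
Why: Directed ortho-lithiation of anisole and 1,2-addition of the hard aryllithium to the ketone, anti to the pseudoaxial C5 vinyl group (held axial by allylic strain with the exocyclic methylene), set the C1 carbinol with aryl trans to vinyl.

Step 5
Reactants: 11 (1S,3R)-3-ethenyl-1-(2-methoxyphenyl)-4,4-dimethyl-2-methylidenecyclohexan-1-ol
Product: 13 (2R,3R)-3-ethenyl-2-(hydroxymethyl)-2-(2-methoxyphenyl)-4,4-dimethylcyclohexan-1-one, via epoxy alcohol 12 (not isolated)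
Conditions: VO(acac)2 (5 mol %), t-BuOOH (1.3 equiv), CH2Cl2, 0 °C; then BF3·OEt2 (20 mol %), −78 → −20 °C
Reagents that add atoms: tert-butyl hydroperoxide (CC(C)(C)OO)
Why: Hydroxyl-directed vanadium epoxidation puts oxygen on the allylic 1,1-disubstituted alkene syn to the tertiary OH (the non-allylic vinyl group is untouched), and the Lewis acid then triggers a stereospecific semipinacol rearrangement of the 2,3-epoxy alcohol in which the electron-rich aryl group, anti-periplanar to the breaking C10–O bond, shifts from C1 to C10 with inversion at C10, creating the quaternary centre with aryl trans and CH2OH cis to the vinyl group.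

Step 6
Reactants: 13 (2R,3R)-3-ethenyl-2-(hydroxymethyl)-2-(2-methoxyphenyl)-4,4-dimethylcyclohexan-1-one
Product: 14 (1R,6R)-6-ethenyl-5'-methoxy-5,5-dimethylspiro[cyclohexane-1,4'-isochromane]-1',2-dione
Conditions: Pd(OAc)2 (10 mol %), Ac-Leu-OH (20 mol %), AgOAc (3 equiv), CO (1 atm), ClCH2CH2Cl, 100 °C
Reagents that add atoms: carbon monoxide ([C-]#[O+])
Why: Hydroxyl-directed ortho C–H palladation by divalent palladium (six-membered palladacycle, only one free ortho position), CO insertion and C–O reductive elimination (C–H carbonylation of a 2-arylethanol, palladium reoxidised by AgOAc) close the isochromanone without touching a stereocenter.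

Step 7
Reactants: 14 (1R,6R)-6-ethenyl-5'-methoxy-5,5-dimethylspiro[cyclohexane-1,4'-isochromane]-1',2-dione
Product: 17 8-acetyl-1α-acetoxy-11-oxo-12-ene 7,20-lactone bearing the C5 vinyl group (C8/C9 epimer mixture), via dilithium enolate alkoxide 15 (not isolated), via diacetylated dienol ether 16 (not isolated)
Conditions: Li (4.2 equiv), NH3(l)/THF, t-BuOH (2.0 equiv), −78 °C; evaporate NH3; Ac2O (5 equiv), THF, −78 → 0 °C; then 1 M HCl, THF, rt
Reagents that add atoms: acetic anhydride (CC(=O)OC(C)=O); water (O)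
Why: Birch reduction of the benzoate-type ring puts sp3 carbons at C8 (ipso, as the lactone enolate) and C12 (para) while methoxy and alkyl stay on double bonds, the C1 ketone is reduced under thermodynamic control to the equatorial 1α-alkoxide, acetic anhydride C-acetylates the enolate at C8 and O-acetylates C1 (Birch reductive acylation), and aqueous acid hydrolyses the enol ether and conjugates the remaining alkene to the C11 enone, C8 and C9 being fixed only later.

Step 8
Reactants: 17 8-acetyl-1α-acetoxy-11-oxo-12-ene 7,20-lactone bearing the C5 vinyl group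
Product: 18 8-acetyl-1α-acetoxy-11-oxo-12-en-6-al 7,20-lactone
Conditions: O3 (1.0 equiv, dye indicator), CH2Cl2/MeOH, −78 °C; Me2S, −78 °C → rt
Reagents that add atoms: ozone (O=[O+][O-])
Why: Ozonolysis with reductive work-up cleaves the terminal vinyl group much faster than the electron-poor enone and leaves the C5 stereocenter untouched.

Step 9
Reactants: 18 8-acetyl-1α-acetoxy-11-oxo-12-en-6-al 7,20-lactone
Product: 19 1α-acetoxy-6β-hydroxy-11-oxo-12-ene 7,20-lactone with the C6–C8 bond (ring B closed; 5β-H, 9β-H)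
Conditions: KOMe (1.2 equiv), 18-crown-6 (1.2 equiv), THF, −40 → 0 °C; AcOH
Reagents that add atoms: none
Why: Methoxide adds to the quaternary 8-acetyl ketone and retro-Claisen cleavage releases the C8 lactone enolate regiospecifically, which closes ring B onto the C6 aldehyde (intramolecular aldol through an open transition state of the crown-complexed potassium enolate, giving the 6β alcohol anti to the lactone carbonyl), while C8 is fixed by the bridging lactone and C9 settles α to the ketone with ring C on the lactone face.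

Step 10
Reactants: 19 1α-acetoxy-6β-hydroxy-11-oxo-12-ene 7,20-lactone with the C6–C8 bond; 20 methyl 2-bromoprop-2-enoate
Product: 22 methyl 2-[(13β)-1α-acetoxy-6β-hydroxy-11-oxo-7,20-lactone-13-yl]prop-2-enoate (11-ketone of the target), via triethylsilyl enol ether 21 (not isolated)
Conditions: NiCl2(dme) (10 mol %), neocuproine (10 mol %), Mn powder (2 equiv), Et3SiCl (1.5 equiv), DMF, 0 °C → rt; then 1 M HCl, THF
Reagents that add atoms: none
Why: Proposed new method: nickel-catalysed reductive conjugate alkenylation of an enone with an α-bromoacrylate, in which zerovalent nickel and Et3SiCl convert the enone into a 1-silyloxyallyl nickel complex on the open β face (the α face of C13 is blocked by the axial lactone carbon C7), Mn reduces it, oxidative addition of the C–Br bond of 20 and C–C reductive elimination form the C13–C16 bond and set C13 (β, equatorial), and acid work-up hydrolyses the silyl enol ether; the closest known reaction is the nickel/Mn/chlorosilane reductive conjugate addition of aryl and simple alkenyl halides to cyclic enones, which has not been shown with an α-bromoacrylate.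

Step 11
Reactants: 22 methyl 2-[(13β)-1α-acetoxy-6β-hydroxy-11-oxo-7,20-lactone-13-yl]prop-2-enoate
Product: 23 CNP0421185.1 (target)
Conditions: (R)-2-methyl-CBS-oxazaborolidine (0.5 equiv), catecholborane (3 equiv), toluene, −78 °C; MeOH, aq NaHCO3
Reagents that add atoms: none
Why: Corey–Bakshi–Shibata reduction, in which the (R)-oxazaborolidine distinguishes the branched C9 side from the C12 methylene and delivers hydride to the α face to give the equatorial (11S) alcohol against the substrate bias, while catecholborane at −78 °C leaves the acrylate, lactone and acetate untouched.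

## Compound list

1 | 2-methylpropanal (isobutyraldehyde) | CC(C)C=O | starting material
2 | but-3-en-2-one (methyl vinyl ketone) | CC(=O)C=C | starting material
3 | 4,4-dimethylcyclohex-2-en-1-one | CC1(C)CCC(=O)C=C1 | intermediate
4 | vinylmagnesium bromide | C=C[Mg]Br | starting material
5 | bromomagnesium (3S)-3-ethenyl-4,4-dimethylcyclohex-1-en-1-olate | Br[Mg]OC1=C[C@H](C=C)C(C)(C)CC1 | intermediate
6 | (2R,3S)-3-ethenyl-2-(hydroxymethyl)-4,4-dimethylcyclohexan-1-one | OC[C@@H]1C(=O)CCC(C)(C)[C@H]1C=C | intermediate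
7 | [(1R,2S)-2-ethenyl-3,3-dimethyl-6-oxocyclohexyl]methyl methanesulfonate | CS(=O)(=O)OC[C@@H]1C(=O)CCC(C)(C)[C@H]1C=C | intermediate
8 | (3R)-3-ethenyl-4,4-dimethyl-2-methylidenecyclohexan-1-one | C=C1C(=O)CCC(C)(C)[C@H]1C=C | intermediate
9 | anisole (methoxybenzene) | COc1ccccc1 | starting material
10 | (2-methoxyphenyl)lithium | [Li]c1ccccc1OC | intermediate
11 | (1S,3R)-3-ethenyl-1-(2-methoxyphenyl)-4,4-dimethyl-2-methylidenecyclohexan-1-ol (aryl trans to vinyl) | C=C1[C@](O)(c2ccccc2OC)CCC(C)(C)[C@H]1C=C | intermediate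
12 | 5-ethenyl-4-(2-methoxyphenyl)-6,6-dimethyl-1-oxaspiro[2.5]octan-4-ol (epoxide oxygen cis to OH, aryl trans to vinyl) | O[C@@]1(c2ccccc2OC)CCC(C)(C)[C@@H](C=C)[C@]13CO3 | intermediate
13 | (2R,3R)-3-ethenyl-2-(hydroxymethyl)-2-(2-methoxyphenyl)-4,4-dimethylcyclohexan-1-one | OC[C@@]1(c2ccccc2OC)C(=O)CCC(C)(C)[C@H]1C=C | intermediate
14 | (1R,6R)-6-ethenyl-5'-methoxy-5,5-dimethylspiro[cyclohexane-1,4'-isochromane]-1',2-dione | COc1cccc2C(=O)OC[C@]3(C(=O)CCC(C)(C)[C@H]3C=C)c12 | intermediate
15 | dilithium salt of the Birch dianion of 14 (C7(OLi)=C8 lactone enolate, C9=C11(OMe), C13=C14, C12H2, 1α-OLi) | COC1=C2C(C=CC1)=C(O[Li])OC[C@]23[C@@H](O[Li])CCC(C)(C)[C@H]3C=C | intermediate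
16 | 8-acetyl-1α-acetoxy-11-methoxy-9(11),13-diene 7,20-lactone with C5 vinyl (C8 epimers) | COC1=C2[C@]3(COC(=O)C2(C(C)=O)C=CC1)[C@@H](OC(C)=O)CCC(C)(C)[C@H]3C=C | intermediate
17 | 8-acetyl-1α-acetoxy-11-oxo-12-ene 7,20-lactone with C5 vinyl (C8/C9 epimers) | O=C1C=CCC2(C(C)=O)C(=O)OC[C@@]3(C12)[C@@H](OC(C)=O)CCC(C)(C)[C@H]3C=C | intermediate
18 | 8-acetyl-1α-acetoxy-11-oxo-12-en-6-al 7,20-lactone (C8/C9 epimers) | O=C1C=CCC2(C(C)=O)C(=O)OC[C@@]3(C12)[C@@H](OC(C)=O)CCC(C)(C)[C@H]3C=O | intermediate
19 | 1α-acetoxy-6β-hydroxy-11-oxo-12-ene 7,20-lactone with the C6–C8 bond (5β-H, 9β-H) | C1=CC(=O)[C@@H]2[C@]3(C1)C(=O)OC[C@]21[C@@H](OC(C)=O)CCC(C)(C)[C@H]1[C@@H]3O | intermediate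
20 | methyl 2-bromoprop-2-enoate | C=C(Br)C(=O)OC | starting material
21 | 11-(triethylsilyloxy)-11-ene silyl enol ether of 22 | C=C(C(=O)OC)[C@@H]1C=C(O[Si](CC)(CC)CC)[C@@H]2[C@]3(C1)C(=O)OC[C@]21[C@@H](OC(C)=O)CCC(C)(C)[C@H]1[C@@H]3O | intermediate
22 | methyl 2-[(13β)-1α-acetoxy-6β-hydroxy-11-oxo-7,20-lactone-13-yl]prop-2-enoate | C=C(C(=O)OC)[C@@H]1CC(=O)[C@@H]2[C@]3(C1)C(=O)OC[C@]21[C@@H](OC(C)=O)CCC(C)(C)[C@H]1[C@@H]3O | intermediate
23 | CNP0421185.1 (1α-acetoxy-6β,11β-dihydroxy 7,20-lactone with 13β 1-(methoxycarbonyl)vinyl group) | C=C(C(=O)OC)[C@@H]1C[C@H](O)[C@@H]2[C@]3(C1)C(=O)OC[C@]21[C@@H](OC(C)=O)CCC(C)(C)[C@H]1[C@@H]3O | target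

## Step count and risks

Total steps: 11. Longest linear sequence: 11 steps (1 → 23); anisole enters in step 4 and methyl 2-bromoacrylate in step 10.

**Step 6 (C–H carbonylation).** The vinyl group can interfere with divalent palladium and the β-hydroxy ketone 13 can lose formaldehyde by retro-aldol. The fallback carries the carbonylation handle as an aryl bromide; it sets out from 8 and comes back at 14. 3-Bromophenol (MeI, K2CO3, acetone) gives 1-bromo-3-methoxybenzene F1. LDA at −78 °C lithiates C2 of F1 to give (2-bromo-6-methoxyphenyl)lithium F2, which adds to 8 to give bromo allylic alcohol F3. The epoxidation/semipinacol sequence of step 5 then leads through bromo epoxy alcohol F4 to bromo hydroxy ketone F5. Intramolecular alkoxycarbonylation with zerovalent palladium formed from Pd(OAc)2/Xantphos (CO 1 atm, Et3N, toluene, 90 °C) closes the lactone to 14.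

**Step 7 (Birch reductive acetylation).** O- instead of C-acetylation, over-reduction or ester cleavage are possible. The fallback protonates the Birch enolate and runs the aldol from the doubly allylic C8–H before the C11 ketone is unmasked; it sets out from 14 and comes back at 19. Ozonolysis of 14 (O3; Me2S) gives keto aldehyde F6. Li/NH3/t-BuOH with NH4Cl quench reduces the arene, the ketone and the aldehyde to dienol ether diol F7. Cu(MeCN)4OTf/bipyridine/TEMPO/N-methylimidazole under air oxidises only the primary alcohol to hydroxy aldehyde F8. Ac2O/pyridine gives acetate F9. DBU in CH2Cl2 then effects the aldol at C8 to aldol product F10, and 1 M HCl hydrolyses the enol ether and conjugates the alkene to give 19.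

**Step 10 (the proposed new nickel coupling).** The bromoacrylate may homocouple or polymerise, or the enone may simply be reduced. The fallback uses known chemistry; it sets out from 19 and comes back at 22. Reversible Michael addition of methyl acetoacetate (DBU, THF) gives the thermodynamically favoured equatorial keto ester F11. Deacetylative methylenation (paraformaldehyde, K2CO3, THF) then converts the acetoacetate unit into the α-methylene ester 22.

## Further compounds

F1 | step 6 | 1-bromo-3-methoxybenzene | COc1cccc(Br)c1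
F2 | step 6 | (2-bromo-6-methoxyphenyl)lithium | [Li]c1c(Br)cccc1OC
F3 | step 6 | bromo allylic alcohol: 1-(2-bromo-6-methoxyphenyl)-3-ethenyl-4,4-dimethyl-2-methylidenecyclohexan-1-ol (aryl trans to vinyl) | C=C1[C@](O)(c2c(Br)cccc2OC)CCC(C)(C)[C@H]1C=C
F4 | step 6 | bromo epoxy alcohol: 4-(2-bromo-6-methoxyphenyl)-5-ethenyl-6,6-dimethyl-1-oxaspiro[2.5]octan-4-ol | O[C@@]1(c2c(Br)cccc2OC)CCC(C)(C)[C@@H](C=C)[C@]13CO3
F5 | step 6 | bromo hydroxy ketone: 2-(2-bromo-6-methoxyphenyl)-3-ethenyl-2-(hydroxymethyl)-4,4-dimethylcyclohexan-1-one | OC[C@@]1(c2c(Br)cccc2OC)C(=O)CCC(C)(C)[C@H]1C=C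
F6 | step 7 | keto aldehyde: 6-formyl analogue of 14 | COc1cccc2C(=O)OC[C@]3(C(=O)CCC(C)(C)[C@H]3C=O)c12
F7 | step 7 | dienol ether diol: 1α-hydroxy-6-hydroxy-11-methoxy-9(11),13-diene 7,20-lactone (6,7-seco, C8–H) | COC1=C2[C@]3(COC(=O)C2C=CC1)[C@@H](O)CCC(C)(C)[C@H]3CO
F8 | step 7 | hydroxy aldehyde: 1α-hydroxy-11-methoxy-9(11),13-dien-6-al 7,20-lactone | COC1=C2[C@]3(COC(=O)C2C=CC1)[C@@H](O)CCC(C)(C)[C@H]3C=O
F9 | step 7 | acetate: 1α-acetoxy-11-methoxy-9(11),13-dien-6-al 7,20-lactone | COC1=C2[C@]3(COC(=O)C2C=CC1)[C@@H](OC(C)=O)CCC(C)(C)[C@H]3C=O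
F10 | step 7 | aldol product: 1α-acetoxy-6β-hydroxy-11-methoxy-9(11),13-diene 7,20-lactone with the C6–C8 bond | COC1=C2[C@]3(C=CC1)C(=O)OC[C@]24[C@@H](OC(C)=O)CCC(C)(C)[C@H]4[C@@H]3O
F11 | step 10 | keto ester: methyl 2-acetyl-2-[(13β)-1α-acetoxy-6β-hydroxy-11-oxo-7,20-lactone-13-yl]acetate | CC(=O)C(C(=O)OC)[C@@H]1CC(=O)[C@@H]2[C@]3(C1)C(=O)OC[C@]21[C@@H](OC(C)=O)CCC(C)(C)[C@H]1[C@@H]3O
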